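| flask | free monomer | initiator | remark | time |
|---|---|---|---|---|
| Sunday's | 0.018 M | 2 mM | run made earlier |  |
| Monday's | 0.027 M | 2 mM | run made earlier |  |
| Wednesday's | 0.036 M | 3 mM | run made earlier |  |
| flask | 0.036 M | 2.0 mM |  | 50 min |

- Sunday's (time / min: monomer in chains / %, free monomer / %): 3.00: 4.7, 96.4; 10.0: 11.0, 88.9; 20.0: 13.6, 84.3; 25.0: 14.7, 84.3; 40.0: 15.0, 82.6; 50.0: 15.5, 81.1
- Monday's (time / min: monomer in chains / %, free monomer / %): 8.00: 11.3, 89.7; 15.0: 16.5, 82.4; 25.0: 22.3, 76.3; 30.0: 24.5, 74.0; 40.0: 26.2, 69.6; 50.0: 29.1, 67.6
- Wednesday's (time / min: monomer in chains / %, free monomer / %): 4.00: 9.1, 90.9; 12.0: 21.7, 77.7; 25.0: 32.3, 64.7; 40.0: 37.5, 57.1; 50.0: 39.0, 55.2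

(scatter of a reading: 0.5 percentage points)

- the average divides the monomer in chains by the number of chains begun, living and dead together
- the numbers in the tables scatter by 0.5 percentage points (one standard deviation)
- the earlier runs do not show the number of chains; that part of a forecast is a guess

- average number of monomer units in a chain (chains begun, living or dead) at 50 min
- part of the free monomer that has reacted at 50 min

Sunday's free monomer was drifting down slowly by its last reading, 14.6 mM, and I took that reading as a floor, the equilibrium monomer concentration. With 0.036 M charged, I reckoned the flask's ceiling at 59.5% conversion.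

I called the free monomer above the floor the excess, and the natural logarithm of the excess charged over the excess left at the last reading the lifetime count. Monday gave 1.22 and Wednesday 1.40, which is less per initiator charged.

So I bounded the flask from above with Monday's count, taken at the same initiator, which gave 41.9%. I bounded it from below with Wednesday's count, taken at the same free monomer and cut in proportion to initiator, which gave 36.1%. Assuming one chain per initiator and Wednesday's 87.1% of reacted monomer in chains, I put dp between 5.65 and 6.57.

The forecast, 37% conversion and dp 6.5, stood inside both brackets, though it called dp a guess: “so this part is a guess”.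

The flask gave 38.1% conversion and dp 6.09, inside both brackets.

free monomer + initiator → living end + monomer in chains (k = 0.140 /M/s); free monomer + living end → monomer in chains + living end, rate k2*[living end]*[free monomer] (k = 0.220 /M/s); monomer in chains + living end → free monomer + living end, rate k3*[living end] as long as [monomer in chains] is above zero (k = 0.00310 /s); living end + monomer in chains → dead end (k = 0.0400 /M/s); free monomer → uncatalysed product (k = 3.50 × 10⁻⁶ /s) Initiation in the flask had half its turnover up to 50 min behind it by 2.34 min, and initiator stood at 0.177% of its charge at 25.0 min, while forward growth on living ends ran on, with half its turnover done by 19.1 min. Living end fell from 0.00151 M at 5.00 min to 7.52 × 10⁻⁴ M at 50.0 min. The flask's lifetime count came to 1.02, below Monday's 1.22. A neighbour flask, the same but charged with 0.022 M of free monomer, reached 26.8% conversion, a count of 1.59.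

The numbers in the tables come from a simulation from invented constants, noise included.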